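**Retrosynthetic overview**
1. Target 20 ⇐ triol enal 19: the C5–O bond is made last by a 5-exo oxa-Michael addition, so the oxolane ring is closed last, on a preformed cyclohexane.
2. The enal ⇐ ketone 16 (isopropenyl addition, oxidative 1,3-transposition); the tertiary carbinol ⇐ MeMgBr on ketone 14.
3. Key disconnection: the CH2–CH2 bond between core and side chain ⇐ ketone homoenolate (β-zincio ketone from cyclopropanol 12) + allylic carbonate 5; a ketone β-carbon is used as the nucleophile against an allylic electrophile.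
4. Cyclopropanol 12 ⇐ face-selective cyclopropanation of silyl enol ether 10 (transient three-membered ring) ⇐ asymmetric conjugate addition to the Baylis–Hillman adduct of enone 6 (the carbocycle is bought).
5. Carbonate 5 ⇐ (1R,5S)-cis-α-irone 2 (the cyclohexene ring is bought and resolved) by olefination, reduction and carbonate formation.

Assumption: commercial α-irone is the usual perfumery-grade racemic mixture of (E)-configured cis and trans isomers, and the ring enantiomer needed is separated from it in step 1.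

**Step 1**
Reactants: 1 α-irone (commercial racemic cis/trans mixture)
Product: 2 (3E)-4-[(1R,5S)-2,5,6,6-tetramethylcyclohex-2-en-1-yl]but-3-en-2-one
Conditions: preparative chiral SFC, cellulose tris(3,5-dimethylphenylcarbamate) phase, CO2/i-PrOH, 35 °C, stacked injections
Reagents that add atoms: none
Why: Chromatographic resolution (no bond is made) separates the four α-irone stereoisomers, and the (1R,5S)-cis isomer collected carries both ring stereocentres of the target, which are not touched again.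

**Step 2**
Reactants: 2 (3E)-4-[(1R,5S)-2,5,6,6-tetramethylcyclohex-2-en-1-yl]but-3-en-2-one
Product: 3 ethyl (2E,4E)-3-methyl-5-[(1R,5S)-2,5,6,6-tetramethylcyclohex-2-en-1-yl]penta-2,4-dienoate
Conditions: (EtO)2P(O)CH2CO2Et, NaH, THF, 0 → 23 °C; minor 2Z isomer removed by chromatography
Reagents that add atoms: triethyl phosphonoacetate, CCOC(=O)CP(=O)(OCC)OCC
Why: Horner–Wadsworth–Emmons olefination of the methyl ketone gives mainly the 2E enoate (ester trans to the dienyl group), and the weakly basic phosphonate anion does not disturb the bis-allylic ring centre.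

**Step 3**
Reactants: 3 ethyl (2E,4E)-3-methyl-5-[(1R,5S)-2,5,6,6-tetramethylcyclohex-2-en-1-yl]penta-2,4-dienoate
Product: 4 (2E,4E)-3-methyl-5-[(1R,5S)-2,5,6,6-tetramethylcyclohex-2-en-1-yl]penta-2,4-dien-1-ol
Conditions: i-Bu2AlH (2.2 equiv), CH2Cl2, −78 °C; aqueous KNaC4H4O6 work-up
Reagents that add atoms: none
Why: 1,2-Reduction of the dienoate by the aluminium hydride gives the allylic alcohol without changing the diene geometry.

**Step 4**
Reactants: 4 (2E,4E)-3-methyl-5-[(1R,5S)-2,5,6,6-tetramethylcyclohex-2-en-1-yl]penta-2,4-dien-1-ol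
Product: 5 methyl (2E,4E)-3-methyl-5-[(1R,5S)-2,5,6,6-tetramethylcyclohex-2-en-1-yl]penta-2,4-dien-1-yl carbonate
Conditions: ClCO2Me, pyridine, CH2Cl2, 0 °C
Reagents that add atoms: methyl chloroformate, COC(=O)Cl
Why: O-Acylation gives a storable allylic carbonate that ionises with zerovalent palladium and releases its own base (methoxide).

**Step 5**
Reactants: 6 1,4-dioxaspiro[4.5]dec-6-en-8-one
Product: 7 7-(hydroxymethyl)-1,4-dioxaspiro[4.5]dec-6-en-8-one
Conditions: 37% aq. HCHO, imidazole (1 equiv), THF/1 M aq. NaHCO3, 23 °C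
Reagents that add atoms: formaldehyde, C=O
Why: Morita–Baylis–Hillman α-hydroxymethylation of the cyclic enone (reversible β-addition of imidazole, trapping of formaldehyde, elimination); no stereocentre is formed.

**Step 6**
Reactants: 7 7-(hydroxymethyl)-1,4-dioxaspiro[4.5]dec-6-en-8-one
Product: 8 7-{[(tert-butyldimethylsilyl)oxy]methyl}-1,4-dioxaspiro[4.5]dec-6-en-8-one
Conditions: TBSCl, imidazole, DMF, 0 → 23 °C
Reagents that add atoms: tert-butyldimethylsilyl chloride, CC(C)(C)[Si](C)(C)Cl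
Why: Silylation of the primary alcohol gives a poor leaving group, which suppresses addition–elimination in the next step.

**Step 7**
Reactants: 8 7-{[(tert-butyldimethylsilyl)oxy]methyl}-1,4-dioxaspiro[4.5]dec-6-en-8-one
Product: 10 tert-butyl{3-[(6S)-7-{[(tert-butyldimethylsilyl)oxy]methyl}-8-[(trimethylsilyl)oxy]-1,4-dioxaspiro[4.5]dec-7-en-6-yl]propoxy}diphenylsilane, via magnesium enolate 9 (not isolated)
Conditions: TBDPSO(CH2)3MgBr (1.3 equiv), Cu(OTf)2 (3 mol%), chiral imidazolinium salt (NHC precursor, 4 mol%), Et2O, −30 °C; then TMSCl, Et3N, DMPU, −30 → 0 °C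
Reagents that add atoms: 3-[(tert-butyldiphenylsilyl)oxy]propylmagnesium bromide, CC(C)(C)[Si](OCCC[Mg]Br)(c1ccccc1)c1ccccc1; chlorotrimethylsilane, C[Si](C)(C)Cl
Why: Copper–NHC-catalysed asymmetric conjugate addition of a Grignard reagent to a 2-substituted cyclohexenone (activated by the γ-ketal) sets C6 under catalyst control (ligand enantiomer chosen for 6S), and O-silylation of the regiodefined enolate gives the tetrasubstituted enol ether before the silyloxymethyl group can eliminate.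

**Step 8**
Reactants: 10 tert-butyl{3-[(6S)-7-{[(tert-butyldimethylsilyl)oxy]methyl}-8-[(trimethylsilyl)oxy]-1,4-dioxaspiro[4.5]dec-7-en-6-yl]propoxy}diphenylsilane
Product: 12 (1S,2S,6R)-1-{[(tert-butyldimethylsilyl)oxy]methyl}-2-{3-[(tert-butyldiphenylsilyl)oxy]propyl}spiro[bicyclo[4.1.0]heptane-3,2'-[1,3]dioxolan]-6-ol, via siloxycyclopropane 11 (not isolated)
Conditions: Et2Zn, CH2I2, CH2Cl2, 0 → 23 °C; pyridine quench; then K2CO3 (cat.), MeOH, 0 °C
Reagents that add atoms: diiodomethane, ICI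
Why: Simmons–Smith (Furukawa) cyclopropanation of the electron-rich enol ether occurs anti to the pseudoaxial C6 side chain, so the new CH2 ends trans and CH2OTBS cis to that chain, which fixes the future quaternary centre; cis ring fusion fixes the carbinol carbon and methanolysis frees the cyclopropanol.

**Step 9 (key step)**
Reactants: 12 (1S,2S,6R)-1-{[(tert-butyldimethylsilyl)oxy]methyl}-2-{3-[(tert-butyldiphenylsilyl)oxy]propyl}spiro[bicyclo[4.1.0]heptane-3,2'-[1,3]dioxolan]-6-ol; 5 methyl (2E,4E)-3-methyl-5-[(1R,5S)-2,5,6,6-tetramethylcyclohex-2-en-1-yl]penta-2,4-dien-1-yl carbonate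
Product: 14 (6S,7S)-7-{[(tert-butyldimethylsilyl)oxy]methyl}-6-{3-[(tert-butyldiphenylsilyl)oxy]propyl}-7-{(3E,5E)-4-methyl-6-[(1R,5S)-2,5,6,6-tetramethylcyclohex-2-en-1-yl]hexa-3,5-dien-1-yl}-1,4-dioxaspiro[4.5]decan-8-one, via zinc homoenolate 13 (not isolated)
Conditions: Et2Zn (0.55 equiv), THF, 0 → 40 °C; then 5 (1.1 equiv), Pd2(dba)3 (2.5 mol%), P(2-furyl)3 (10 mol%), THF/DMA, 40 °C
Reagents that add atoms: none
Why: Proposed new method: ethane loss gives the zinc cyclopropoxide, whose strained bond between the carbinol carbon and the CH2 group opens to the primary β-zincio ketone 13 (a ketone homoenolate; the other bond would give a tertiary alkylzinc), and this neopentyl-type alkyl, which has no β-hydrogen, transmetalates to the π-allylpalladium formed from 5 and reductively eliminates at the unsubstituted allyl terminus with the 2E geometry kept (the dienyl group stays syn), so a ketone β-carbon and an allylic carbon, both normally electrophilic, are joined while the quaternary centre from step 8 is untouched; the closest known reactions are copper- or palladium-catalysed allylation, arylation and acylation of zinc homoenolates made from cyclopropanols or siloxycyclopropanes, and Negishi-type allyl–alkyl coupling.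

**Step 10**
Reactants: 14 (6S,7S)-7-{[(tert-butyldimethylsilyl)oxy]methyl}-6-{3-[(tert-butyldiphenylsilyl)oxy]propyl}-7-{(3E,5E)-4-methyl-6-[(1R,5S)-2,5,6,6-tetramethylcyclohex-2-en-1-yl]hexa-3,5-dien-1-yl}-1,4-dioxaspiro[4.5]decan-8-one
Product: 15 (6S,7S,8S)-7-{[(tert-butyldimethylsilyl)oxy]methyl}-6-{3-[(tert-butyldiphenylsilyl)oxy]propyl}-8-methyl-7-{(3E,5E)-4-methyl-6-[(1R,5S)-2,5,6,6-tetramethylcyclohex-2-en-1-yl]hexa-3,5-dien-1-yl}-1,4-dioxaspiro[4.5]decan-8-ol
Conditions: MeMgBr, THF, −78 → −20 °C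
Reagents that add atoms: methylmagnesium bromide, C[Mg]Br
Why: Grignard 1,2-addition to the α-quaternary cyclohexanone: in the chair with CH2OTBS axial, equatorial approach is blocked by that group and the small nucleophile adds axially from the opposite face, giving the tertiary alcohol with OH cis to CH2OTBS (8S).

**Step 11**
Reactants: 15 (6S,7S,8S)-7-{[(tert-butyldimethylsilyl)oxy]methyl}-6-{3-[(tert-butyldiphenylsilyl)oxy]propyl}-8-methyl-7-{(3E,5E)-4-methyl-6-[(1R,5S)-2,5,6,6-tetramethylcyclohex-2-en-1-yl]hexa-3,5-dien-1-yl}-1,4-dioxaspiro[4.5]decan-8-ol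
Product: 16 (2S,3S,4S)-3-{[(tert-butyldimethylsilyl)oxy]methyl}-2-{3-[(tert-butyldiphenylsilyl)oxy]propyl}-4-hydroxy-4-methyl-3-{(3E,5E)-4-methyl-6-[(1R,5S)-2,5,6,6-tetramethylcyclohex-2-en-1-yl]hexa-3,5-dien-1-yl}cyclohexan-1-one
Conditions: PPTS (0.2 equiv), acetone/H2O 10:1, 45 °C
Reagents that add atoms: water, O
Why: Acid-catalysed hydrolysis of the dioxolane with a buffer acid that spares both silyl ethers, the tertiary alcohol and the diene and is too weak to enolise the new ketone, so C2 is not epimerised.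

**Step 12**
Reactants: 16 (2S,3S,4S)-3-{[(tert-butyldimethylsilyl)oxy]methyl}-2-{3-[(tert-butyldiphenylsilyl)oxy]propyl}-4-hydroxy-4-methyl-3-{(3E,5E)-4-methyl-6-[(1R,5S)-2,5,6,6-tetramethylcyclohex-2-en-1-yl]hexa-3,5-dien-1-yl}cyclohexan-1-one
Product: 17 (1S,2S,3S)-2-{[(tert-butyldimethylsilyl)oxy]methyl}-3-{3-[(tert-butyldiphenylsilyl)oxy]propyl}-1-methyl-2-{(3E,5E)-4-methyl-6-[(1R,5S)-2,5,6,6-tetramethylcyclohex-2-en-1-yl]hexa-3,5-dien-1-yl}-4-(prop-1-en-2-yl)cyclohexane-1,4-diol (both C4 epimers)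
Conditions: CH2=C(CH3)MgBr (4 equiv), CeCl3 (4 equiv), THF, −78 °C
Reagents that add atoms: isopropenylmagnesium bromide, CC(=C)[Mg]Br
Why: Organocerium 1,2-addition is non-basic, so the hindered ketone is neither enolised nor epimerised at the adjacent centre (one equivalent is spent on the free OH), and both C4 epimers are carried on because this carbon becomes sp2 in the next step.

**Step 13**
Reactants: 17 (1S,2S,3S)-2-{[(tert-butyldimethylsilyl)oxy]methyl}-3-{3-[(tert-butyldiphenylsilyl)oxy]propyl}-1-methyl-2-{(3E,5E)-4-methyl-6-[(1R,5S)-2,5,6,6-tetramethylcyclohex-2-en-1-yl]hexa-3,5-dien-1-yl}-4-(prop-1-en-2-yl)cyclohexane-1,4-diol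
Product: 18 2-[(2R,3S,4S)-3-{[(tert-butyldimethylsilyl)oxy]methyl}-2-{3-[(tert-butyldiphenylsilyl)oxy]propyl}-4-hydroxy-4-methyl-3-{(3E,5E)-4-methyl-6-[(1R,5S)-2,5,6,6-tetramethylcyclohex-2-en-1-yl]hexa-3,5-dien-1-yl}cyclohexylidene]propanal (E/Z mixture at the ylidene bond)
Conditions: pyridinium chlorochromate (3 equiv), NaOAc, 4 Å molecular sieves, CH2Cl2, 23 °C
Reagents that add atoms: pyridinium chlorochromate, [O-][Cr](=O)(=O)Cl.c1cc[nH+]cc1
Why: Babler–Dauben oxidative 1,3-transposition: the tertiary allylic chromate ester undergoes a [3,3] shift to the primary allylic chromate, which is oxidised to the tetrasubstituted enal (oxygen delivered from chromium), while the non-allylic tertiary alcohol is inert and the alkene geometry is irrelevant because this carbon becomes sp3 in the last step.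

**Step 14**
Reactants: 18 2-[(2R,3S,4S)-3-{[(tert-butyldimethylsilyl)oxy]methyl}-2-{3-[(tert-butyldiphenylsilyl)oxy]propyl}-4-hydroxy-4-methyl-3-{(3E,5E)-4-methyl-6-[(1R,5S)-2,5,6,6-tetramethylcyclohex-2-en-1-yl]hexa-3,5-dien-1-yl}cyclohexylidene]propanal
Product: 20 (2S)-2-[(1S,2S,5R,8S)-2-hydroxy-8-(3-hydroxypropyl)-2-methyl-1-{(3E,5E)-4-methyl-6-[(1R,5S)-2,5,6,6-tetramethylcyclohex-2-en-1-yl]hexa-3,5-dien-1-yl}-6-oxabicyclo[3.2.1]octan-5-yl]propanal (CNP0419303.1), via triol enal 19 (not isolated)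
Conditions: Bu4NF (3 equiv), THF, 0 → 23 °C, 12 h
Reagents that add atoms: none
Why: Fluoride desilylation is followed by 5-exo-trig intramolecular oxa-Michael addition of the CH2OH group, which sits 1,3-diaxial over the enal β-carbon, so the bicyclic geometry fixes C5; the aldehyde α-centre is set by reversible enolisation under the basic conditions, which is argued (not proven) to favour the 2S epimer with methyl anti to C8 and the hydrogen facing the C8 side chain.

**Compound list**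
1 | α-irone, commercial perfumery grade, (3E)-4-(2,5,6,6-tetramethylcyclohex-2-en-1-yl)but-3-en-2-one as racemic cis/trans mixture | CC1=CCC(C)C(C)(C)C1/C=C/C(C)=O | starting material
2 | (3E)-4-[(1R,5S)-2,5,6,6-tetramethylcyclohex-2-en-1-yl]but-3-en-2-one (cis-α-irone, single enantiomer) | CC1=CC[C@H](C)C(C)(C)[C@@H]1/C=C/C(C)=O | intermediate
3 | ethyl (2E,4E)-3-methyl-5-[(1R,5S)-2,5,6,6-tetramethylcyclohex-2-en-1-yl]penta-2,4-dienoate | CC1=CC[C@H](C)C(C)(C)[C@@H]1/C=C/C(C)=C/C(=O)OCC | intermediate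
4 | (2E,4E)-3-methyl-5-[(1R,5S)-2,5,6,6-tetramethylcyclohex-2-en-1-yl]penta-2,4-dien-1-ol | CC1=CC[C@H](C)C(C)(C)[C@@H]1/C=C/C(C)=C/CO | intermediate
5 | methyl (2E,4E)-3-methyl-5-[(1R,5S)-2,5,6,6-tetramethylcyclohex-2-en-1-yl]penta-2,4-dien-1-yl carbonate | CC1=CC[C@H](C)C(C)(C)[C@@H]1/C=C/C(C)=C/COC(=O)OC | intermediate
6 | 1,4-dioxaspiro[4.5]dec-6-en-8-one | O=C1C=CC2(CC1)OCCO2 | starting material
7 | 7-(hydroxymethyl)-1,4-dioxaspiro[4.5]dec-6-en-8-one | O=C1C(CO)=CC2(CC1)OCCO2 | intermediate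
8 | 7-{[(tert-butyldimethylsilyl)oxy]methyl}-1,4-dioxaspiro[4.5]dec-6-en-8-one | O=C1C(CO[Si](C)(C)C(C)(C)C)=CC2(CC1)OCCO2 | intermediate
9 | bromomagnesium enolate of (6S)-7-{[(tert-butyldimethylsilyl)oxy]methyl}-6-{3-[(tert-butyldiphenylsilyl)oxy]propyl}-1,4-dioxaspiro[4.5]decan-8-one (C7=C8 enolate) | Br[Mg]OC1=C(CO[Si](C)(C)C(C)(C)C)[C@H](CCCO[Si](c3ccccc3)(c3ccccc3)C(C)(C)C)C2(CC1)OCCO2 | intermediate
10 | tert-butyl{3-[(6S)-7-{[(tert-butyldimethylsilyl)oxy]methyl}-8-[(trimethylsilyl)oxy]-1,4-dioxaspiro[4.5]dec-7-en-6-yl]propoxy}diphenylsilane | C[Si](C)(C)OC1=C(CO[Si](C)(C)C(C)(C)C)[C@H](CCCO[Si](c3ccccc3)(c3ccccc3)C(C)(C)C)C2(CC1)OCCO2 | intermediate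
11 | trimethylsilyl ether of 12, (1S,2S,6R)-configured, cyclopropane CH2 trans to the C2 side chain | C[Si](C)(C)O[C@]12C[C@@]1(CO[Si](C)(C)C(C)(C)C)[C@H](CCCO[Si](c3ccccc3)(c3ccccc3)C(C)(C)C)C3(CC2)OCCO3 | intermediate
12 | (1S,2S,6R)-1-{[(tert-butyldimethylsilyl)oxy]methyl}-2-{3-[(tert-butyldiphenylsilyl)oxy]propyl}spiro[bicyclo[4.1.0]heptane-3,2'-[1,3]dioxolan]-6-ol | O[C@]12C[C@@]1(CO[Si](C)(C)C(C)(C)C)[C@H](CCCO[Si](c3ccccc3)(c3ccccc3)C(C)(C)C)C3(CC2)OCCO3 | intermediate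
13 | bis{[(6S,7R)-7-{[(tert-butyldimethylsilyl)oxy]methyl}-6-{3-[(tert-butyldiphenylsilyl)oxy]propyl}-8-oxo-1,4-dioxaspiro[4.5]decan-7-yl]methyl}zinc | [Zn](C[C@@]1(CO[Si](C)(C)C(C)(C)C)[C@H](CCCO[Si](c2ccccc2)(c2ccccc2)C(C)(C)C)C2(CCC1=O)OCCO2)C[C@@]1(CO[Si](C)(C)C(C)(C)C)[C@H](CCCO[Si](c2ccccc2)(c2ccccc2)C(C)(C)C)C2(CCC1=O)OCCO2 | intermediate
14 | (6S,7S)-7-{[(tert-butyldimethylsilyl)oxy]methyl}-6-{3-[(tert-butyldiphenylsilyl)oxy]propyl}-7-{(3E,5E)-4-methyl-6-[(1R,5S)-2,5,6,6-tetramethylcyclohex-2-en-1-yl]hexa-3,5-dien-1-yl}-1,4-dioxaspiro[4.5]decan-8-one | CC1=CC[C@H](C)C(C)(C)[C@@H]1/C=C/C(C)=C/CC[C@@]2(CO[Si](C)(C)C(C)(C)C)[C@H](CCCO[Si](c3ccccc3)(c3ccccc3)C(C)(C)C)C3(CCC2=O)OCCO3 | intermediate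
15 | (6S,7S,8S)-7-{[(tert-butyldimethylsilyl)oxy]methyl}-6-{3-[(tert-butyldiphenylsilyl)oxy]propyl}-8-methyl-7-{(3E,5E)-4-methyl-6-[(1R,5S)-2,5,6,6-tetramethylcyclohex-2-en-1-yl]hexa-3,5-dien-1-yl}-1,4-dioxaspiro[4.5]decan-8-ol | CC1=CC[C@H](C)C(C)(C)[C@@H]1/C=C/C(C)=C/CC[C@@]2(CO[Si](C)(C)C(C)(C)C)[C@H](CCCO[Si](c3ccccc3)(c3ccccc3)C(C)(C)C)C3(CC[C@]2(C)O)OCCO3 | intermediate
16 | (2S,3S,4S)-3-{[(tert-butyldimethylsilyl)oxy]methyl}-2-{3-[(tert-butyldiphenylsilyl)oxy]propyl}-4-hydroxy-4-methyl-3-{(3E,5E)-4-methyl-6-[(1R,5S)-2,5,6,6-tetramethylcyclohex-2-en-1-yl]hexa-3,5-dien-1-yl}cyclohexan-1-one | CC1=CC[C@H](C)C(C)(C)[C@@H]1/C=C/C(C)=C/CC[C@@]2(CO[Si](C)(C)C(C)(C)C)[C@H](CCCO[Si](c3ccccc3)(c3ccccc3)C(C)(C)C)C(=O)CC[C@]2(C)O | intermediate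
17 | (1S,2S,3S)-2-{[(tert-butyldimethylsilyl)oxy]methyl}-3-{3-[(tert-butyldiphenylsilyl)oxy]propyl}-1-methyl-2-{(3E,5E)-4-methyl-6-[(1R,5S)-2,5,6,6-tetramethylcyclohex-2-en-1-yl]hexa-3,5-dien-1-yl}-4-(prop-1-en-2-yl)cyclohexane-1,4-diol, both C4 epimers | CC1=CC[C@H](C)C(C)(C)[C@@H]1/C=C/C(C)=C/CC[C@@]2(CO[Si](C)(C)C(C)(C)C)[C@H](CCCO[Si](c3ccccc3)(c3ccccc3)C(C)(C)C)C(O)(C(C)=C)CC[C@]2(C)O | intermediate
18 | 2-[(2R,3S,4S)-3-{[(tert-butyldimethylsilyl)oxy]methyl}-2-{3-[(tert-butyldiphenylsilyl)oxy]propyl}-4-hydroxy-4-methyl-3-{(3E,5E)-4-methyl-6-[(1R,5S)-2,5,6,6-tetramethylcyclohex-2-en-1-yl]hexa-3,5-dien-1-yl}cyclohexylidene]propanal, E/Z mixture at the ylidene bond | CC1=CC[C@H](C)C(C)(C)[C@@H]1/C=C/C(C)=C/CC[C@@]2(CO[Si](C)(C)C(C)(C)C)[C@H](CCCO[Si](c3ccccc3)(c3ccccc3)C(C)(C)C)C(=C(C)C=O)CC[C@]2(C)O | intermediate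
19 | 2-[(2R,3S,4S)-4-hydroxy-3-(hydroxymethyl)-2-(3-hydroxypropyl)-4-methyl-3-{(3E,5E)-4-methyl-6-[(1R,5S)-2,5,6,6-tetramethylcyclohex-2-en-1-yl]hexa-3,5-dien-1-yl}cyclohexylidene]propanal | CC1=CC[C@H](C)C(C)(C)[C@@H]1/C=C/C(C)=C/CC[C@@]2(CO)[C@H](CCCO)C(=C(C)C=O)CC[C@]2(C)O | intermediate
20 | (2S)-2-[(1S,2S,5R,8S)-2-hydroxy-8-(3-hydroxypropyl)-2-methyl-1-{(3E,5E)-4-methyl-6-[(1R,5S)-2,5,6,6-tetramethylcyclohex-2-en-1-yl]hexa-3,5-dien-1-yl}-6-oxabicyclo[3.2.1]octan-5-yl]propanal | CC1=CC[C@H](C)C(C)(C)[C@@H]1/C=C/C(C)=C/CC[C@]12CO[C@]([C@H](C)C=O)(CC[C@]1(C)O)[C@H]2CCCO | target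

**Step count and risks**
Total steps: 14. Longest linear sequence: 10 steps (steps 5–14 from 6; the irone branch, steps 1–4 then 9–14, is also 10).

Steps most likely to fail:

Step 9 (homoenolate allylation). Risks are slow transmetalation of the neopentyl alkylzinc, O-allylation of the zinc alkoxide, or transfer of the allyl group to zinc. The fallback sets out from 12 and returns at 14. N-Iodosuccinimide (CH2Cl2, 0 °C) opens the cyclopropanol at the same CH2–carbinol bond to give the β-iodo ketone F3. Nickel-catalysed reductive cross-electrophile coupling of the β-iodo ketone F3 with carbonate 5 (NiCl2(dme), 4,4'-di-tert-butyl-2,2'-bipyridine, Zn, DMA, 23 °C) then lets the neopentyl radical be captured by the allylnickel species at its primary terminus. This replaces closed-shell transmetalation by radical capture.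

Step 7 (asymmetric conjugate addition to the 2-substituted enone). Risks are low reactivity or low enantioselectivity with the α-substituent, and loss of the silyloxy group from the enolate. The fallback sets out from 6 and returns at 10. The same copper–NHC catalyst adds TBDPSO(CH2)3MgBr to the unsubstituted enone 6, a better-precedented substrate class, and the magnesium enolate is trapped with monomeric formaldehyde to give the trans hydroxymethyl ketone F1. TBSCl/imidazole converts it into the bis-silyl ether F2. Thermodynamic enol silylation (TMSOTf, Et3N, CH2Cl2, 0 °C) towards the more substituted, silyloxymethyl-bearing carbon then gives 10; the C7 configuration of F1 and F2 is lost at this point and does not matter.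

Step 14 (desilylation and oxa-Michael closure). Risks are a poor epimer ratio at the aldehyde α-carbon, competing addition of the hydroxypropyl OH, and γ-deprotonation of the enal by fluoride. The fallback sets out from 18 and returns at 20. HF·pyridine buffered with pyridine (THF, 0 °C) removes only the TBS ether, and DBU (CH2Cl2, 0 °C) closes the ring with the side-chain alcohol still protected, giving the TBDPS-protected oxabicyclic aldehyde F4 together with its α-epimer. NaBH4 (MeOH, 0 °C) reduces the mixture to configurationally stable alcohols, from which the (2R)-alcohol F5 is separated by chromatography. Dess–Martin periodinane/NaHCO3 returns the aldehyde F4 as a single epimer, and HF·pyridine (THF, 23 °C) removes the TBDPS group without base to give 20.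

**Further compounds**
F1 | step 7 | (6S,7R)-6-{3-[(tert-butyldiphenylsilyl)oxy]propyl}-7-(hydroxymethyl)-1,4-dioxaspiro[4.5]decan-8-one | OC[C@H]1[C@H](CCCO[Si](c2ccccc2)(c2ccccc2)C(C)(C)C)C2(CCC1=O)OCCO2
F2 | step 7 | (6S,7R)-7-{[(tert-butyldimethylsilyl)oxy]methyl}-6-{3-[(tert-butyldiphenylsilyl)oxy]propyl}-1,4-dioxaspiro[4.5]decan-8-one | CC(C)(C)[Si](C)(C)OC[C@H]1[C@H](CCCO[Si](c2ccccc2)(c2ccccc2)C(C)(C)C)C2(CCC1=O)OCCO2
F3 | step 9 | (6S,7R)-7-{[(tert-butyldimethylsilyl)oxy]methyl}-6-{3-[(tert-butyldiphenylsilyl)oxy]propyl}-7-(iodomethyl)-1,4-dioxaspiro[4.5]decan-8-one | IC[C@@]1(CO[Si](C)(C)C(C)(C)C)[C@H](CCCO[Si](c2ccccc2)(c2ccccc2)C(C)(C)C)C2(CCC1=O)OCCO2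
F4 | step 14 | (2S)-2-[(1S,2S,5R,8S)-8-{3-[(tert-butyldiphenylsilyl)oxy]propyl}-2-hydroxy-2-methyl-1-{(3E,5E)-4-methyl-6-[(1R,5S)-2,5,6,6-tetramethylcyclohex-2-en-1-yl]hexa-3,5-dien-1-yl}-6-oxabicyclo[3.2.1]octan-5-yl]propanal | CC1=CC[C@H](C)C(C)(C)[C@@H]1/C=C/C(C)=C/CC[C@]12CO[C@]([C@H](C)C=O)(CC[C@]1(C)O)[C@H]2CCCO[Si](c1ccccc1)(c1ccccc1)C(C)(C)C
F5 | step 14 | (2R)-2-[(1S,2S,5R,8S)-8-{3-[(tert-butyldiphenylsilyl)oxy]propyl}-2-hydroxy-2-methyl-1-{(3E,5E)-4-methyl-6-[(1R,5S)-2,5,6,6-tetramethylcyclohex-2-en-1-yl]hexa-3,5-dien-1-yl}-6-oxabicyclo[3.2.1]octan-5-yl]propan-1-ol | CC1=CC[C@H](C)C(C)(C)[C@@H]1/C=C/C(C)=C/CC[C@]12CO[C@]([C@H](C)CO)(CC[C@]1(C)O)[C@H]2CCCO[Si](c1ccccc1)(c1ccccc1)C(C)(C)C
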